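## Analysis of the target

The target (12) is a p-terphenyl: a fully substituted central benzene ring that carries a 4-hydroxyphenyl ring at C3 and at C6. On the central ring C1 and C2 bear benzoyloxy groups and C4 and C5 bear free hydroxyls, so the four ring oxygens form two vicinal pairs that differ only in acylation. There is no stereocentre, and a mirror plane through the midpoints of the C1–C2 and C4–C5 bonds makes the two outer rings and the two esters equivalent, so each can be introduced in a twofold operation. The sensitive groups are the two aryl benzoates, which phenoxides and other bases cleave or transfer, and the electron-rich catechol, which air oxidises to the o-quinone once it is free. The difficulty is to tell the two oxygen pairs apart on a crowded, hexasubstituted ring, since any route through a symmetric tetrol has four equivalent hydroxyls to differentiate. The strategy rests on the fact that C1 is para to the oxygen on C4, C2 is para to the oxygen on C5, and C1 and C2 are the only hydrogen-bearing carbons of the central ring of a 3,6-diarylcatechol. The two ester C–O bonds can therefore be made directly from C–H bonds of a protected catechol, with the benzoates arriving already in place.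

## Retrosynthetic reasoning

12 is traced back to 11 by replacing four O–H bonds with O–Si bonds: a di-tert-butylsilylene bridging the catechol oxygens and a triisopropylsilyl ether on each outer phenol. Silicon is chosen because acidic fluoride removes it without forming a phenoxide, so the aryl benzoates are left alone, and one operation frees all four hydroxyls. In 12 each ester is flanked by the other ester and by an aryl group, so no acyl shift to a neighbouring hydroxyl is possible once the phenols are free. The forward reaction has to open a strained dioxasilole and cleave two hindered aryl silyl ethers without touching the esters.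

11 is cut at the two bonds between the ester oxygens and C5 and C6 of the benzodioxasilole, which leads to 8 and two molecules of 9. Cutting the acyl C–O bonds instead would lead to a tetrol whose two oxygen pairs would have to be distinguished. Cutting at the ring carbon avoids this, because one pair is present and masked from the start and the other arrives as benzoate. C5 and C6 are the only C–H positions of the central ring and each is para to one dioxasilole oxygen, which is where an arene radical cation of this type accepts a nucleophile. The forward reaction, an anodic oxidation, has to form two C–O bonds at adjacent, hindered carbons by way of 10 and has to prefer the central ring over the outer rings.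

8 is cut at the two biaryl bonds at C4 and C7, which gives the dibromide 4 and two molecules of the aryl bromide 2. The symmetry allows one twofold coupling, and the outer rings come from a purchasable para-substituted phenol. The aryl partner is used as its zinc derivative 6, made from 2 through the lithium compound 5, and the coupling passes through the monoarylated bromide 7. An organozinc coupling is chosen because it runs without water or base, so none of the Si–O bonds is exposed to hydrolysis.

4 is cut at the two Si–O bonds of the dioxasilole and leads to the catechol 3, whose bromines already sit at the carbons that become the biaryl bonds. The silylene masks the catechol during the coupling and keeps the oxygen lone pairs in a planar five-membered ring, conjugated with the arene, for the oxidation. Its tert-butyl groups shield silicon against nucleophiles.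

2 is cut at its Si–O bond and leads to 4-bromophenol 1. The bulky silyl group is placed here so that it later screens the ortho positions of the outer rings, and the para bromine is the handle for metalation.

## Alternatives that were turned down

Alternative 1: The central ring is disconnected into two identical three-carbon units, each an arylpyruvate ester A1 (methyl 3-[4-(benzyloxy)phenyl]-2-oxopropanoate).
- Key step: two molecules of A1, enolised by a hydride base in a hot hydrocarbon solvent, would acylate each other's benzylic carbon with their ester carbon and close the ring as the dihydroxyquinone A2 (2,5-bis[4-(benzyloxy)phenyl]-3,6-dihydroxy-1,4-benzoquinone).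
- For: it follows the biogenetic logic of the terphenylquinones, uses no metal and no electrolysis, and builds the whole hexasubstituted ring with both aryl groups and all four oxygens in one step. On ring construction it is stronger than the chosen route.
- Against: the ketone carbonyl of A1 is more electrophilic than its ester, so aldol-type self-condensation to butenolides competes with the double ester acylation. More seriously, A2 and the tetrol A3 obtained on reduction (3,6-bis[4-(benzyloxy)phenyl]benzene-1,2,4,5-tetrol) carry four oxygens that symmetry makes equivalent, while the target needs one vicinal pair benzoylated and the other free. Nothing in A3 biases this, so a statistical mono-bridging of one pair, benzoylation, unbridging and hydrogenolysis would follow.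
- Comparison: the short ring synthesis is paid for afterwards in differentiation steps. The chosen strategy offers instead an oxygen pattern that is differentiated from the first step.

Alternative 2: Both outer phenol rings are disconnected, each into an acetaldehyde arm on the central ring and butenone A5.
- Key step: the dialdehyde A4 (2,2'-[5,6-bis(benzoyloxy)-1,3-benzodioxole-4,7-diyl]diacetaldehyde) would react twice with A5 by amine-catalysed Michael addition at the benzylic carbon and acid-promoted aldol closure between the aldehyde carbon and the ketone methyl. The product is the bis(cyclohexenone) A6 (4,7-bis(4-oxocyclohex-2-en-1-yl)-1,3-benzodioxole-5,6-diyl dibenzoate).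
- For: the esters are in place on the central ring before anything else is built, so their position is never in question, and the annulation of α-aryl aldehydes with enones to 4-arylcyclohexenones is an established reaction type. On the placement of the esters it is as strong as any route.
- Against: it constructs two benzene rings that can be bought as 1. A4 itself needs a fully substituted benzodioxole with two homologated arms, and A6 is still two dehydrogenations away from the phenols, so the two stereocentres it creates are made only to be destroyed. The methylene acetal then has to be removed with strong Lewis acids or oxidants that endanger the aryl benzoates. The benzoates of A4 also sit next to the aldehyde arms and would meet a nucleophilic secondary amine in the key step.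
- Comparison: this route is much longer and weaker on step economy. The chosen strategy secures the ester positions through the para-directing catechol oxygens and not through prior construction.

Alternative 3: The central ring is disconnected by a retro-Diels–Alder cut into a diene that carries both aryl groups and both benzoates and a dienophile that supplies the catechol carbons.
- Key step: the Z,Z-diene A7 ((1Z,3Z)-1,4-bis[4-(benzyloxy)phenyl]buta-1,3-diene-2,3-diyl dibenzoate) and the dienophile A8 (4,5-dichloro-1,3-dioxol-2-one) would combine thermally to the meso endo cycloadduct A9. Hydrolysis of the chlorinated carbonate would give a 1,2-dione that reaches the aromatic level by two enolisations, without an oxidant, and hydrogenolysis would finish.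
- For: every oxygen is placed by construction, the two pairs are differentiated by their origin, the aromatisation is redox-neutral, and no C–H selectivity is involved. On regiochemical certainty this alternative is stronger than the chosen strategy.
- Against: A7 is a bis(enol ester) of a 1,4-diaryl-2,3-diketone that must be made with defined geometry at both double bonds. A8 is a tetrasubstituted, weakly activated dienophile that needs forcing temperatures with a diene substituted at all four carbons. The benzoates are labile enol esters until the ring is aromatic, yet they must survive the hydrolytic unmasking of the dione. A8 also has to be prepared.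
- Comparison: the chosen strategy offers a shorter sequence from purchasable aromatics, C–C bonds made by a dependable cross-coupling, esters that are only ever aryl esters, and risk concentrated in one late step that can be studied on an easily made precursor.

Key step: step 4

Assumption: 3,6-dibromobenzene-1,2-diol (3) and dry tetrabutylammonium benzoate are treated as purchasable.

## Route

Step 1
Reactants: 1 4-bromophenol
Product: 2 (4-bromophenoxy)triisopropylsilane
Conditions: iPr3SiCl, imidazole, DMF, rt
Reagents that add atoms: chlorotriisopropylsilane, CC(C)[Si](Cl)(C(C)C)C(C)C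
Why: Imidazole-promoted O-silylation of a phenol; the bulky silyl ether withstands organolithium reagents at low temperature and later screens the ortho positions of the outer rings.

Step 2
Reactants: 3 3,6-dibromobenzene-1,2-diol
Product: 4 4,7-dibromo-2,2-di-tert-butyl-1,3,2-benzodioxasilole
Conditions: tBu2Si(OTf)2, 2,6-lutidine, CH2Cl2, 0 °C to rt
Reagents that add atoms: di-tert-butylsilyl bis(trifluoromethanesulfonate), CC(C)(C)[Si](OS(=O)(=O)C(F)(F)F)(OS(=O)(=O)C(F)(F)F)C(C)(C)C
Why: Cyclic silylene formation on a 1,2-diol; the bis(triflate) is reactive enough for the weakly nucleophilic brominated catechol and the second Si–O bond closes a five-membered ring.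

Step 3
Reactants: 2 (4-bromophenoxy)triisopropylsilane (slightly more than two equivalents); 4 4,7-dibromo-2,2-di-tert-butyl-1,3,2-benzodioxasilole
Product: 8 2,2-di-tert-butyl-4,7-bis[4-(triisopropylsilyloxy)phenyl]-1,3,2-benzodioxasilole, via aryllithium 5 (not isolated), via arylzinc chloride 6 (not isolated), via monoaryl bromide 7 (not isolated)
Conditions: n-BuLi, THF, −78 °C; ZnCl2, −78 °C to rt; then 4, Pd(OAc)2 (cat.), SPhos, THF, 50 °C
Reagents that add atoms: none
Why: Bromine–lithium exchange, transmetalation to zinc and a twofold Negishi coupling; the medium is neutral and anhydrous, so the dioxasilole and the aryl silyl ethers are not hydrolysed, and the biarylphosphine ligand handles the electron-rich bromide next to the ring oxygen.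

Step 4
Reactants: 8 2,2-di-tert-butyl-4,7-bis[4-(triisopropylsilyloxy)phenyl]-1,3,2-benzodioxasilole; 9 benzoic acid (two molecules)
Product: 11 2,2-di-tert-butyl-4,7-bis[4-(triisopropylsilyloxy)phenyl]-1,3,2-benzodioxasilole-5,6-diyl dibenzoate, via monobenzoate 10 (not isolated)
Conditions: graphite anode, Pt cathode, undivided cell, dry Bu4N(O2CPh), PhCO2H (excess), MeCN/CH2Cl2, rt, controlled potential, about 4 F/mol
Reagents that add atoms: none
Why: Proposed new method: the closest known reaction type is the anodic nuclear acyloxylation of alkoxyarenes through their radical cations, which has not been shown on a silyl-protected catechol or twice on neighbouring carbons of so crowded a ring. 8 should give up one electron at the carbon anode to a radical cation centred on the doubly oxygenated central ring, from which the outer rings are twisted, and most electrophilic at C5 and C6, each para to one dioxasilole oxygen; benzoate adds at C5, the cyclohexadienyl radical is oxidised at once and the resulting cation loses its proton to benzoate, giving 10 (an ECEC sequence). 10 is harder to oxidise, but the same sequence at C6, para to the second ring oxygen, should give 11, after which the central ring has no hydrogen left and two esters have raised the potential, so the current should fall off. At the cathode the protons of 9 are reduced to dihydrogen and benzoate is regenerated, so the ammonium salt acts only as electrolyte and base and 9 is what is consumed. No ring is closed and no stereocentre is formed. The selectivity needed is central ring against outer rings: the para positions of the outer rings are taken by the biaryl bonds, and their ortho positions are less activated in the radical cation and screened by the triisopropylsilyl groups. The benzoate is supplied as its dry tetrabutylammonium salt with an excess of 9 and is not made with aqueous or methanolic hydroxide, because water, methanol or hydroxide would compete for the radical cation and cleave the aryl silyl ethers, and because benzoate hydrogen-bonded to 9 is harder to oxidise than the arene. Attack of benzoate at silicon in the radical cation, which would open the dioxasilole towards the o-quinone, is held back by the tert-butyl and isopropyl groups.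

Step 5
Reactants: 11 2,2-di-tert-butyl-4,7-bis[4-(triisopropylsilyloxy)phenyl]-1,3,2-benzodioxasilole-5,6-diyl dibenzoate
Product: 12 4,4'',5',6'-tetrahydroxy-[1,1':4',1''-terphenyl]-2',3'-diyl dibenzoate
Conditions: HF·pyridine (excess), THF/pyridine, 0 °C to rt, argon, degassed work-up
Reagents that add atoms: none
Why: Fluoride-driven cleavage of all four Si–O bonds (global desilylation) in an acidic medium, where the freed phenols stay protonated and cannot attack the aryl benzoates; the freed hydroxyls have no ester on a neighbouring carbon, so no acyl shift is possible.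

## Compound list

1 | 4-bromophenol | Oc1ccc(Br)cc1 | starting material
2 | (4-bromophenoxy)triisopropylsilane | CC(C)[Si](C(C)C)(C(C)C)Oc1ccc(Br)cc1 | intermediate
3 | 3,6-dibromobenzene-1,2-diol | Oc1c(O)c(Br)ccc1Br | starting material
4 | 4,7-dibromo-2,2-di-tert-butyl-1,3,2-benzodioxasilole | CC(C)(C)[Si]1(C(C)(C)C)Oc2c(Br)ccc(Br)c2O1 | intermediate
5 | [4-(triisopropylsilyloxy)phenyl]lithium | [Li]c1ccc(O[Si](C(C)C)(C(C)C)C(C)C)cc1 | intermediate
6 | chloro[4-(triisopropylsilyloxy)phenyl]zinc | Cl[Zn]c1ccc(O[Si](C(C)C)(C(C)C)C(C)C)cc1 | intermediate
7 | 4-bromo-2,2-di-tert-butyl-7-[4-(triisopropylsilyloxy)phenyl]-1,3,2-benzodioxasilole | CC(C)[Si](C(C)C)(C(C)C)Oc1ccc(cc1)-c1ccc(Br)c2O[Si](C(C)(C)C)(C(C)(C)C)Oc12 | intermediate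
8 | 2,2-di-tert-butyl-4,7-bis[4-(triisopropylsilyloxy)phenyl]-1,3,2-benzodioxasilole | CC(C)[Si](C(C)C)(C(C)C)Oc1ccc(cc1)-c1ccc(-c2ccc(O[Si](C(C)C)(C(C)C)C(C)C)cc2)c2O[Si](C(C)(C)C)(C(C)(C)C)Oc12 | intermediate
9 | benzoic acid | O=C(O)c1ccccc1 | starting material
10 | 2,2-di-tert-butyl-4,7-bis[4-(triisopropylsilyloxy)phenyl]-1,3,2-benzodioxasilol-5-yl benzoate | CC(C)[Si](C(C)C)(C(C)C)Oc1ccc(cc1)-c1c(OC(=O)c2ccccc2)cc(-c2ccc(O[Si](C(C)C)(C(C)C)C(C)C)cc2)c2O[Si](C(C)(C)C)(C(C)(C)C)Oc12 | intermediate
11 | 2,2-di-tert-butyl-4,7-bis[4-(triisopropylsilyloxy)phenyl]-1,3,2-benzodioxasilole-5,6-diyl dibenzoate | CC(C)[Si](C(C)C)(C(C)C)Oc1ccc(cc1)-c1c(OC(=O)c2ccccc2)c(OC(=O)c2ccccc2)c(-c2ccc(O[Si](C(C)C)(C(C)C)C(C)C)cc2)c2O[Si](C(C)(C)C)(C(C)(C)C)Oc12 | intermediate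
12 | 4,4'',5',6'-tetrahydroxy-[1,1':4',1''-terphenyl]-2',3'-diyl dibenzoate | O=C(Oc1c(OC(=O)c2ccccc2)c(-c2ccc(O)cc2)c(O)c(O)c1-c1ccc(O)cc1)c1ccccc1 | target

## Step count and least certain steps

Total: 5 steps. Longest linear sequence: 4 steps (steps 1, 3, 4, 5; step 2 feeds step 3).

**Step 4 (key step).**
- Risk: misdirected attack of benzoate. This could be substitution on an outer ring ortho to the silyloxy group, or ipso attack at a biaryl carbon followed by loss of the silyl group. The charge of the radical cation is shared to some extent with the outer rings.
- Risk: collapse of the radical cation at a Si–O bond, since silyl aryl ether radical cations can shed silicon to a nucleophile.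
- Risk: stalling after the first substitution, because C6 of 10 lies between an aryl group and an ester and the potential of 10 approaches that of the benzoate.
- Fallback (known chemistry): it sets out from 2, converted into the zinc reagent 6 through 5 as in step 3, and returns at 11.
  - Purchasable 2,5-dibromo-3,6-dihydroxy-1,4-benzoquinone F1 is reduced with aqueous Na2S2O4 to 3,6-dibromobenzene-1,2,4,5-tetrol F2.
  - One equivalent of tBu2Si(OTf)2 with 2,6-lutidine bridges one vicinal pair of hydroxyls to give 4,7-dibromo-2,2-di-tert-butyl-1,3,2-benzodioxasilole-5,6-diol F3. The two pairs are equivalent, so a statistical share of doubly bridged material is separated after the next operation.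
  - Benzoylation in the same flask (PhCOCl, pyridine) gives 4,7-dibromo-2,2-di-tert-butyl-1,3,2-benzodioxasilole-5,6-diyl dibenzoate F4.
  - A twofold Negishi coupling of F4 with 6 under the catalyst of step 3, which leaves aryl esters alone, passes through the monoarylated bromide F5 and gives 11.
  - Here the four oxygens are in place before the biaryl bonds are made, and no C–H bond has to be functionalised.

**Step 3.**
- Risk: incomplete second coupling, protodemetalation of the zinc reagent, or opening of the strained dioxasilole by aryllithium left over from an incomplete transmetalation. The electron-rich bromide next to a ring oxygen adds slowly to zerovalent palladium.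
- Fallback: it sets out from 3 and from the aryllithium 5 and returns at 8.
  - 3 is converted with MeOCH2Cl and iPr2NEt into 1,4-dibromo-2,3-bis(methoxymethoxy)benzene F6.
  - 5 is quenched with 2-isopropoxy-4,4,5,5-tetramethyl-1,3,2-dioxaborolane to give triisopropyl[4-(4,4,5,5-tetramethyl-1,3,2-dioxaborolan-2-yl)phenoxy]silane F7.
  - A twofold Suzuki–Miyaura coupling (Pd(dppf)Cl2, K3PO4, dioxane/H2O, 80 °C) leads through the monoarylated bromide F8 to the 2',3'-bis(methoxymethoxy)terphenyl F9.
  - The acetals are removed with HCl in MeOH/THF, which aryl triisopropylsilyl ethers tolerate, to give 3,6-bis[4-(triisopropylsilyloxy)phenyl]benzene-1,2-diol F10.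
  - Silylene formation as in step 2 gives 8.
  - The aqueous base of the coupling never meets the dioxasilole, which is put on last.

**Step 5.**
- Risk: slow cleavage of the two hindered aryl silyl ethers under acidic fluoride. If the medium is made more basic to speed it, benzoyl transfer or loss through phenoxides becomes likely.
- Risk: air oxidation of the freed electron-rich catechol during work-up.
- Fallback: it sets out from 4 and returns at 12; the outer phenols are carried as benzyl ethers. It presupposes that the anodic step tolerates benzyl ethers.
  - 1-(Benzyloxy)-4-bromobenzene F11 is taken through [4-(benzyloxy)phenyl]lithium F12 to [4-(benzyloxy)phenyl]zinc chloride F13.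
  - F13 is coupled twice with 4 as in step 3, by way of the monoarylated bromide F14, to give 4,7-bis[4-(benzyloxy)phenyl]-2,2-di-tert-butyl-1,3,2-benzodioxasilole F15.
  - Electrolysis with 9 as in step 4 gives, through the monobenzoate F16, the dibenzoate F17.
  - HF·pyridine then has only the strained dioxasilole to open and gives 3,6-bis[4-(benzyloxy)phenyl]-4,5-dihydroxy-1,2-phenylene dibenzoate F18.
  - Hydrogenolysis (H2, Pd/C, EtOAc/THF) removes the benzyl ethers under neutral conditions and gives 12.

## Further compounds

F1 | step 4 | 2,5-dibromo-3,6-dihydroxy-1,4-benzoquinone | O=C1C(Br)=C(O)C(=O)C(Br)=C1O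
F2 | step 4 | 3,6-dibromobenzene-1,2,4,5-tetrol | Oc1c(O)c(Br)c(O)c(O)c1Br
F3 | step 4 | 4,7-dibromo-2,2-di-tert-butyl-1,3,2-benzodioxasilole-5,6-diol | CC(C)(C)[Si]1(C(C)(C)C)Oc2c(Br)c(O)c(O)c(Br)c2O1
F4 | step 4 | 4,7-dibromo-2,2-di-tert-butyl-1,3,2-benzodioxasilole-5,6-diyl dibenzoate | CC(C)(C)[Si]1(C(C)(C)C)Oc2c(Br)c(OC(=O)c3ccccc3)c(OC(=O)c3ccccc3)c(Br)c2O1
F5 | step 4 | 4-bromo-2,2-di-tert-butyl-7-[4-(triisopropylsilyloxy)phenyl]-1,3,2-benzodioxasilole-5,6-diyl dibenzoate | CC(C)[Si](C(C)C)(C(C)C)Oc1ccc(cc1)-c1c(OC(=O)c2ccccc2)c(OC(=O)c2ccccc2)c(Br)c2O[Si](C(C)(C)C)(C(C)(C)C)Oc12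
F6 | step 3 | 1,4-dibromo-2,3-bis(methoxymethoxy)benzene | COCOc1c(Br)ccc(Br)c1OCOC
F7 | step 3 | triisopropyl[4-(4,4,5,5-tetramethyl-1,3,2-dioxaborolan-2-yl)phenoxy]silane | CC(C)[Si](C(C)C)(C(C)C)Oc1ccc(cc1)B1OC(C)(C)C(C)(C)O1
F8 | step 3 | {[4'-bromo-2',3'-bis(methoxymethoxy)-[1,1'-biphenyl]-4-yl]oxy}triisopropylsilane | COCOc1c(Br)ccc(-c2ccc(O[Si](C(C)C)(C(C)C)C(C)C)cc2)c1OCOC
F9 | step 3 | {[2',3'-bis(methoxymethoxy)-[1,1':4',1''-terphenyl]-4,4''-diyl]bis(oxy)}bis(triisopropylsilane) | COCOc1c(-c2ccc(O[Si](C(C)C)(C(C)C)C(C)C)cc2)ccc(-c2ccc(O[Si](C(C)C)(C(C)C)C(C)C)cc2)c1OCOC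
F10 | step 3 | 3,6-bis[4-(triisopropylsilyloxy)phenyl]benzene-1,2-diol | Oc1c(-c2ccc(O[Si](C(C)C)(C(C)C)C(C)C)cc2)ccc(-c2ccc(O[Si](C(C)C)(C(C)C)C(C)C)cc2)c1O
F11 | step 5 | 1-(benzyloxy)-4-bromobenzene | Brc1ccc(OCc2ccccc2)cc1
F12 | step 5 | [4-(benzyloxy)phenyl]lithium | [Li]c1ccc(OCc2ccccc2)cc1
F13 | step 5 | [4-(benzyloxy)phenyl]zinc chloride | Cl[Zn]c1ccc(OCc2ccccc2)cc1
F14 | step 5 | 4-[4-(benzyloxy)phenyl]-7-bromo-2,2-di-tert-butyl-1,3,2-benzodioxasilole | CC(C)(C)[Si]1(C(C)(C)C)Oc2c(Br)ccc(-c3ccc(OCc4ccccc4)cc3)c2O1
F15 | step 5 | 4,7-bis[4-(benzyloxy)phenyl]-2,2-di-tert-butyl-1,3,2-benzodioxasilole | CC(C)(C)[Si]1(C(C)(C)C)Oc2c(-c3ccc(OCc4ccccc4)cc3)ccc(-c3ccc(OCc4ccccc4)cc3)c2O1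
F16 | step 5 | 4,7-bis[4-(benzyloxy)phenyl]-2,2-di-tert-butyl-1,3,2-benzodioxasilol-5-yl benzoate | CC(C)(C)[Si]1(C(C)(C)C)Oc2c(-c3ccc(OCc4ccccc4)cc3)c(OC(=O)c3ccccc3)cc(-c3ccc(OCc4ccccc4)cc3)c2O1
F17 | step 5 | 4,7-bis[4-(benzyloxy)phenyl]-2,2-di-tert-butyl-1,3,2-benzodioxasilole-5,6-diyl dibenzoate | CC(C)(C)[Si]1(C(C)(C)C)Oc2c(-c3ccc(OCc4ccccc4)cc3)c(OC(=O)c3ccccc3)c(OC(=O)c3ccccc3)c(-c3ccc(OCc4ccccc4)cc3)c2O1
F18 | step 5 | 3,6-bis[4-(benzyloxy)phenyl]-4,5-dihydroxy-1,2-phenylene dibenzoate | O=C(Oc1c(OC(=O)c2ccccc2)c(-c2ccc(OCc3ccccc3)cc2)c(O)c(O)c1-c1ccc(OCc2ccccc2)cc1)c1ccccc1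
A1 | alternative 1 | methyl 3-[4-(benzyloxy)phenyl]-2-oxopropanoate | COC(=O)C(=O)Cc1ccc(OCc2ccccc2)cc1
A2 | alternative 1 | 2,5-bis[4-(benzyloxy)phenyl]-3,6-dihydroxy-1,4-benzoquinone | O=C1C(O)=C(c2ccc(OCc3ccccc3)cc2)C(=O)C(O)=C1c1ccc(OCc2ccccc2)cc1
A3 | alternative 1 | 3,6-bis[4-(benzyloxy)phenyl]benzene-1,2,4,5-tetrol | Oc1c(O)c(-c2ccc(OCc3ccccc3)cc2)c(O)c(O)c1-c1ccc(OCc2ccccc2)cc1
A4 | alternative 2 | 2,2'-[5,6-bis(benzoyloxy)-1,3-benzodioxole-4,7-diyl]diacetaldehyde | O=CCc1c(OC(=O)c2ccccc2)c(OC(=O)c2ccccc2)c(CC=O)c2OCOc12
A5 | alternative 2 | but-3-en-2-one | CC(=O)C=C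
A6 | alternative 2 | 4,7-bis(4-oxocyclohex-2-en-1-yl)-1,3-benzodioxole-5,6-diyl dibenzoate (one diastereomer) | O=C1CC[C@@H](C=C1)c1c(OC(=O)c2ccccc2)c(OC(=O)c2ccccc2)c([C@H]2CCC(=O)C=C2)c2OCOc12
A7 | alternative 3 | (1Z,3Z)-1,4-bis[4-(benzyloxy)phenyl]buta-1,3-diene-2,3-diyl dibenzoate | c1ccccc1COc1ccc(cc1)/C=C(\OC(=O)c1ccccc1)/C(OC(=O)c1ccccc1)=C/c1ccc(OCc2ccccc2)cc1
A8 | alternative 3 | 4,5-dichloro-1,3-dioxol-2-one | O=C1OC(Cl)=C(Cl)O1
A9 | alternative 3 | meso endo 3a,7a-dichloro-4,7-bis[4-(benzyloxy)phenyl]-2-oxo-3a,4,7,7a-tetrahydro-1,3-benzodioxole-5,6-diyl dibenzoate | O=C1O[C@]2(Cl)[C@H](c3ccc(OCc4ccccc4)cc3)C(OC(=O)c3ccccc3)=C(OC(=O)c3ccccc3)[C@H](c3ccc(OCc4ccccc4)cc3)[C@]2(Cl)O1
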